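**Assumption:** the target has no stereocentre and no stereogenic double bond, so it is achiral; "single enantiomer" is taken to mean the constitution shown (seventeen CH2 groups between the nitrile carbon and the pyrrole).

**Retrosynthetic overview**
- Last bond formed: pyrrole C5–CH2, by direct palladium/norbornene-mediated C5–H alkylation of unprotected pyrrole-2-carboxaldehyde with 18-bromooctadecanenitrile. The formyl group is already in place, so the usual acylation/reduction/Vilsmeier sequence is avoided.
- 18-Bromooctadecanenitrile is cut at C10–C11: cross-metathesis of undec-10-enenitrile with 9-bromonon-1-ene, then alkene hydrogenation.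
- No ring is formed; the only ring (pyrrole) is bought as pyrrole-2-carboxaldehyde. No protecting groups, no stereocentres.

**Route**

Step 1
Reactants: 1 undec-10-enenitrile (3 equiv); 2 9-bromonon-1-ene (1 equiv)
Product: 3 18-bromooctadec-10-enenitrile (E/Z mixture; E major)
Conditions: second-generation Grubbs catalyst RuCl2(=CHPh)(PCy3)(H2IMes) (2 mol%), 1,4-benzoquinone (10 mol%), CH2Cl2, 40 °C, argon sweep to remove ethene
Reagents that add atoms: none
Why: Olefin cross-metathesis of two unhindered terminal alkenes, driven by loss of ethene; the three-fold excess of cheap 1 pushes the statistical distribution toward the cross product, the homodimers (a polar dinitrile and a non-polar dibromide) separate easily from 3 on silica, benzoquinone suppresses ruthenium-hydride chain walking, and the E/Z ratio is irrelevant because the alkene is saturated next.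

Step 2
Reactants: 3 18-bromooctadec-10-enenitrile
Product: 4 18-bromooctadecanenitrile
Conditions: H2 (1 atm), PtO2 (3 mol%), EtOAc, rt, stopped after uptake of 1 equiv H2
Reagents that add atoms: none
Why: Heterogeneous catalytic hydrogenation; the unhindered 1,2-disubstituted alkene is saturated on platinum in neutral EtOAc at 1 atm far faster than the nitrile is reduced or the primary C–Br bond is hydrogenolysed, and both alkene isomers converge on one product.

Step 3
Reactants: 4 18-bromooctadecanenitrile (1 equiv); 5 1H-pyrrole-2-carbaldehyde (2 equiv)
Product: 6 18-(5-formyl-1H-pyrrol-2-yl)octadecanenitrile (target)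
Conditions: PdCl2(MeCN)2 (10 mol%), norbornene (2 equiv), KHCO3 (3 equiv), DMA, 90 °C, air
Reagents that add atoms: none
Why: Catellani-type palladium/norbornene-mediated C–H alkylation of an NH-pyrrole carrying a 2-acceptor group: N-palladation by divalent palladium and norbornene insertion steer C–H palladation to the only free carbon next to nitrogen (C5), the primary bromide 4 adds oxidatively to the palladacycle (tetravalent palladium), and C–C reductive elimination followed by norbornene extrusion and protonation releases the 5-alkylated NH-pyrrole and returns divalent palladium, while the weak base KHCO3 keeps direct N-alkylation slow and nitrile and aldehyde are untouched.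

**Compound list**
1 | undec-10-enenitrile | C=CCCCCCCCCC#N | starting material
2 | 9-bromonon-1-ene | C=CCCCCCCCBr | starting material
3 | 18-bromooctadec-10-enenitrile (E/Z mixture; SMILES of the major E isomer) | N#CCCCCCCCC/C=C/CCCCCCCBr | intermediate
4 | 18-bromooctadecanenitrile | N#CCCCCCCCCCCCCCCCCCBr | intermediate
5 | 1H-pyrrole-2-carbaldehyde | O=Cc1ccc[nH]1 | starting material
6 | 18-(5-formyl-1H-pyrrol-2-yl)octadecanenitrile (the target natural product; achiral) | N#CCCCCCCCCCCCCCCCCCc1ccc(C=O)[nH]1 | target

**Total step count:** 3
**Longest linear sequence:** 3 steps (1/2 → 3 → 4 → 6)

**Steps most likely to fail, with fallbacks**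

Step 3 (highest risk: the aldehyde-bearing pyrrole may react sluggishly, or N-alkylation may compete). The fallback sets out from 4 and replaces C–H functionalisation by a cross-coupling of two prefunctionalised partners. Zinc is inserted into the C–Br bond of 4 (Zn dust, I2 5 mol%, DMA, 80 °C; the nitrile is tolerated) to give (17-cyanoheptadecyl)zinc bromide F3. This is added slowly to commercial 5-bromo-1H-pyrrole-2-carbaldehyde (1.5 equiv) with Pd(OAc)2 (2 mol%) and SPhos (4 mol%) in THF/DMA at 25–40 °C. In this Negishi sp3–sp2 coupling the biarylphosphine catalyst turns over faster than the alkylzinc halide is protonated by the N–H or adds to the aldehyde. The fallback comes back to the route at 6.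

Step 1 (statistical product distribution and possible chain-walked homologues that are hard to remove from a long-chain product). The fallback sets out from 1 and builds the chain by a sp3–sp3 coupling instead of metathesis. Hydroboration of 1 with 9-BBN (THF, 0 °C to rt) gives 11-(9-borabicyclo[3.3.1]nonan-9-yl)undecanenitrile F1. Without isolation it is coupled with a four-fold excess of commercial 1,7-dibromoheptane under alkyl–alkyl Suzuki–Miyaura conditions (Pd(OAc)2 4 mol%, PCy3 8 mol%, K3PO4·H2O, THF, rt). The bulky electron-rich phosphine allows oxidative addition of the unactivated primary bromide and outruns β-hydride elimination, and the excess dibromide, recovered by distillation, suppresses double coupling. This delivers the saturated bromide directly, bypasses 3 and step 2, and comes back to the route at 4.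

Step 2 (possible C–Br hydrogenolysis or partial nitrile reduction on the metal surface). The fallback sets out from 3 and changes the order of events. Compound 3 is used directly in the C–H alkylation with 5 under the step 3 conditions to give 18-(5-formyl-1H-pyrrol-2-yl)octadec-10-enenitrile F2 (E/Z mixture), in which the bromide is already consumed. The remote alkene is then saturated last with diimide generated from dipotassium azodicarboxylate and AcOH (MeOH/pyridine, rt, reagent added in portions because trans-alkenes react slowly). Diimide transfers hydrogen only to the unpolarised C=C bond and leaves aldehyde, nitrile and pyrrole alone, and this precursor, unlike sulfonylhydrazides, cannot condense with the aldehyde. The fallback comes back to the route at 6.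

**Further compounds**
F1 | step 1 | 11-(9-borabicyclo[3.3.1]nonan-9-yl)undecanenitrile | N#CCCCCCCCCCCB1C2CCCC1CCC2
F2 | step 2 | 18-(5-formyl-1H-pyrrol-2-yl)octadec-10-enenitrile (E/Z mixture; SMILES of the E isomer) | N#CCCCCCCCC/C=C/CCCCCCCc1ccc(C=O)[nH]1
F3 | step 3 | (17-cyanoheptadecyl)zinc bromide | N#CCCCCCCCCCCCCCCCCC[Zn]Br
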